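## Retrosynthetic overview

1. The last C=C bond is C11=C12, made by Wittig reaction of the C25 phosphonium salt 19 (ε half) with the C15 keto-enal ester 34 (β half, already carrying the C8 ketone and the C19 dodecenoate). C11′=C12′ comes from the C15 salt 14 and the C10 dialdehyde 15.
2. β half: (4R,6R)-actinol → enol triflate → allyl → aldehyde 25 → vinyl ketone 28 → Morita–Baylis–Hillman adduct with glyoxal mono-acetal. Esterification with a 1,3-acyloxy shift then sets the C19 ester and the C9=C10 geometry.
3. ε half: the side chain is grown from an ethynyl group on C6′ (acetylide + methyl vinyl ketone, then trans-hydroalumination). The C3′ carbinol comes from reagent-controlled reduction of enone 9.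
4. Key disconnection C4′–C5′: the ε ring is closed from the achiral diyne 7 by an enantioselective, group-selective gold-catalysed enol–yne (Conia-ene-type) cyclisation. The enabling feature is that C6′ of the ε ring carries two two-carbon unsaturated arms, C5′(–C18′)=C4′ in the ring and C7′=C8′ in the chain, so it is a latent diethynylmethine, while C3′–C4′ is a latent methyl ketone.
5. Ring order: the ε ring is the only ring formed (step 6); the β ring comes from the chiral pool.

Key step: step 6

Remark: locants such as C6′ follow the carotenoid numbering of the target (β end unprimed, ε end primed). The two Wittig steps are assumed to give E/Z mixtures at the new bond that are equilibrated to all-E within the step. Compounds 1, 2, 11, 15, 20, 23, 26, 29 and 31 are taken as purchased.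

## Route

Step 1
Reactants: 1 methyl 2,2-dimethylpent-4-enoate; 2 lithium (trimethylsilyl)acetylide (2.3 equiv, THF solution)
Product: 3 3-(2-methylpent-4-en-2-yl)-1,5-bis(trimethylsilyl)penta-1,4-diyn-3-ol
Conditions: THF, −78 °C → 40 °C; aq. NH4Cl
Reagents that add atoms: none
Why: Double addition of the lithium acetylide to the hindered ester (acyl substitution to the ynone, then fast 1,2-addition, so no ketone accumulates) should give the tertiary bis-propargylic alcohol without forming a stereocentre.

Step 2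
Reactants: 3 3-(2-methylpent-4-en-2-yl)-1,5-bis(trimethylsilyl)penta-1,4-diyn-3-ol
Product: 4 [3-(2-methylpent-4-en-2-yl)penta-1,4-diyne-1,5-diyl]bis(trimethylsilane)
Conditions: Et3SiH, CF3CO2H, CH2Cl2, −40 → 0 °C
Reagents that add atoms: none
Why: Kursanov–Parnes ionic hydrogenation: the acid ionises the tertiary alcohol to a carbenium ion stabilised by both alkynes, which should take hydride from the silane at the central carbon because the silylated alkyne termini are shielded, while the unactivated terminal alkene is not protonated at this temperature.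

Step 3
Reactants: 4 [3-(2-methylpent-4-en-2-yl)penta-1,4-diyne-1,5-diyl]bis(trimethylsilane)
Product: 5 4,4-dimethyl-7-(trimethylsilyl)-5-[(trimethylsilyl)ethynyl]hept-6-yn-2-one
Conditions: PdCl2 (10 mol%), CuCl (co-catalyst), O2 (1 atm), DMF/H2O 7:1, rt
Reagents that add atoms: water, O
Why: Tsuji–Wacker oxidation of the terminal alkene next to a quaternary carbon should give the methyl ketone by Markovnikov hydroxypalladation, the silyl-capped internal alkynes being poor ligands for divalent palladium under these conditions.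

Step 4
Reactants: 5 4,4-dimethyl-7-(trimethylsilyl)-5-[(trimethylsilyl)ethynyl]hept-6-yn-2-one
Product: 6 5-ethynyl-4,4-dimethylhept-6-yn-2-one
Conditions: AgNO3 (10 mol%), MeOH/H2O/CH2Cl2, rt
Reagents that add atoms: none
Why: Silver-catalysed protodesilylation of the two alkynylsilanes is neutral, so neither the ketone nor the base-sensitive bis-propargylic C–H (risk of allene formation) should be touched.

Step 5
Reactants: 6 5-ethynyl-4,4-dimethylhept-6-yn-2-one
Product: 7 tert-butyl[(5-ethynyl-4,4-dimethylhept-1-en-6-yn-2-yl)oxy]dimethylsilane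
Conditions: LiN(iPr)2 (1.05 equiv), THF, −78 °C; tBuMe2SiCl, DMPU, −78 → 0 °C
Reagents that add atoms: tert-butyldimethylsilyl chloride, CC(C)(C)[Si](C)(C)Cl
Why: Kinetic deprotonation of the methyl ketone at the methyl group (the ketone α-C–H is more acidic than the alkyne C–H and the neopentyl CH2 is hindered) followed by O-silylation should give the terminal silyl enol ether regioselectively.

Step 6
Reactants: 7 tert-butyl[(5-ethynyl-4,4-dimethylhept-1-en-6-yn-2-yl)oxy]dimethylsilane
Product: 9 (4S)-4-ethynyl-3,5,5-trimethylcyclohex-2-en-1-one, via exo-methylene ketone 8 (not isolated)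
Conditions: (DTBM-SEGPHOS)(AuCl)2 (3 mol%), AgNTf2 (6 mol%), MeOH (2 equiv), CH2Cl2, −30 °C; then DABCO (10 mol%), 0 °C
Reagents that add atoms: none
Why: Proposed new method: a cationic monovalent gold centre held in the chiral pocket of the digold bisphosphine complex π-activates one of the two enantiotopic ethynyl groups on C6′ of 7, the enol ether carbon C4′ attacks the internal alkyne carbon C5′ anti to gold, methanol takes the silyl group and protonates the vinyl–gold bond to give exo-methylene ketone 8, and DABCO then moves the exocyclic double bond into conjugation to give enone 9 with the C4′=C5′ bond of the target. The closest known reactions are the gold-catalysed carbocyclisation of silyl enol ethers onto alkynes (a Conia-ene-type reaction, including enantioselective versions with chiral bisphosphine complexes of gold or palladium) and the gold-catalysed enantioselective desymmetrisation of 1,4-diynes by heteroatom nucleophiles; what is new is a carbon nucleophile in the group-selective step. The ε ring is closed in the 6-exo-dig mode, favoured by Markovnikov attack on a terminal alkyne and by the gem-dimethyl group at C1′. The only new stereocentre, C6′, is set by the catalyst, which selects the enantiotopic alkyne; the ligand antipode that leads to (4S)-9 is to be fixed in a first screen. The step needs group selectivity between the two alkynes (chiral ligand), C-cyclisation and a single cyclisation (O-attack would need an eight-membered ring and the second alkyne has no partner left), enol regiocontrol (the C2′ enol could only close a four-membered ring) and migration of the double bond towards C4′ and not C6′ (conjugation with the ketone, with a base too weak to remove the γ-proton at C6′).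

Step 7
Reactants: 9 (4S)-4-ethynyl-3,5,5-trimethylcyclohex-2-en-1-one
Product: 10 (1R,4S)-4-ethynyl-3,5,5-trimethylcyclohex-2-en-1-ol
Conditions: (S)-2-methyl-CBS-oxazaborolidine (20 mol%), catecholborane, toluene, −78 °C; aq. NaOH work-up
Reagents that add atoms: none
Why: Corey–Bakshi–Shibata reduction: with the alkenyl arm as the large group the (S)-oxazaborolidine should deliver hydride to the face that gives the (1R) carbinol, trans to the ethynyl group, under reagent control while catecholborane leaves the alkyne alone at −78 °C, and the (1R,4R) epimer arising from any (4R)-9 is separable, so the step also upgrades enantiomeric purity.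

Step 8
Reactants: 10 (1R,4S)-4-ethynyl-3,5,5-trimethylcyclohex-2-en-1-ol; 11 but-3-en-2-one (methyl vinyl ketone)
Product: 12 (1R,4R)-4-(3-hydroxy-3-methylpent-4-en-1-yn-1-yl)-3,5,5-trimethylcyclohex-2-en-1-ol (both C9′ epimers)
Conditions: n-BuLi (2.05 equiv), THF, −78 → −20 °C; then 11, −78 °C; aq. NH4Cl
Reagents that add atoms: none
Why: Deprotonation of the hydroxyl and the alkyne C–H gives a dianion whose lithium acetylide should add 1,2 to the enone at low temperature (alkynylation of a ketone); the new carbinol centre C9′ is formed without control and is erased in step 10.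

Step 9
Reactants: 12 (1R,4R)-4-(3-hydroxy-3-methylpent-4-en-1-yn-1-yl)-3,5,5-trimethylcyclohex-2-en-1-ol
Product: 13 (1R,4R)-4-[(1E)-3-hydroxy-3-methylpenta-1,4-dien-1-yl]-3,5,5-trimethylcyclohex-2-en-1-ol
Conditions: NaAlH2(OCH2CH2OMe)2, THF, 0 °C → rt; aq. Rochelle salt
Reagents that add atoms: none
Why: Alkoxide-directed trans-hydroalumination of the propargylic alcohol followed by protonolysis should give only the E alkene C7′=C8′, isolated alkenes being inert to the aluminium hydride.

Step 10
Reactants: 13 (1R,4R)-4-[(1E)-3-hydroxy-3-methylpenta-1,4-dien-1-yl]-3,5,5-trimethylcyclohex-2-en-1-ol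
Product: 14 {(2E,4E)-5-[(1R,4R)-4-hydroxy-2,6,6-trimethylcyclohex-2-en-1-yl]-3-methylpenta-2,4-dien-1-yl}triphenylphosphonium bromide
Conditions: PPh3·HBr, MeOH/CH2Cl2, 0 °C → rt
Reagents that add atoms: triphenylphosphine hydrobromide, [Br-].[PH+](c1ccccc1)(c1ccccc1)c1ccccc1
Why: Ionisation of the doubly allylic tertiary alcohol and capture of the pentadienyl cation by PPh3 at the unhindered terminus (allylic substitution with transposition, the classical C15 Wittig-salt formation from vinyl carbinols) should give the conjugated 9′E dienyl salt, the secondary allylic 3′-OH ionising far more slowly and the stereocentres staying untouched.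

Step 11
Reactants: 14 {(2E,4E)-5-[(1R,4R)-4-hydroxy-2,6,6-trimethylcyclohex-2-en-1-yl]-3-methylpenta-2,4-dien-1-yl}triphenylphosphonium bromide; 15 (2E,4E,6E)-2,7-dimethylocta-2,4,6-trienedial (3 equiv)
Product: 17 (2E,4E,6E,8E,10E,12E)-13-[(1R,4R)-4-hydroxy-2,6,6-trimethylcyclohex-2-en-1-yl]-2,7,11-trimethyltrideca-2,4,6,8,10,12-hexaenal, via 8Z isomer 16 (not isolated)
Conditions: NaOMe, MeOH/CH2Cl2, 0 °C → rt; then heptane, reflux
Reagents that add atoms: none
Why: Wittig olefination of the semistabilised ylide with an excess of the symmetrical dialdehyde should give the mono-condensation product as an E/Z mixture at the new C11′=C12′ bond, and heating equilibrates the Z isomer 16 to the all-E aldehyde 17.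

Step 12
Reactants: 17 (2E,4E,6E,8E,10E,12E)-13-[(1R,4R)-4-hydroxy-2,6,6-trimethylcyclohex-2-en-1-yl]-2,7,11-trimethyltrideca-2,4,6,8,10,12-hexaenal
Product: 18 (2E,4E,6E,8E,10E,12E)-13-[(1R,4R)-4-hydroxy-2,6,6-trimethylcyclohex-2-en-1-yl]-2,7,11-trimethyltrideca-2,4,6,8,10,12-hexaen-1-ol
Conditions: NaBH4, MeOH/THF, 0 °C
Reagents that add atoms: none
Why: 1,2-Reduction of the polyenal by the borohydride should give the primary allylic alcohol without touching the polyene.

Step 13
Reactants: 18 (2E,4E,6E,8E,10E,12E)-13-[(1R,4R)-4-hydroxy-2,6,6-trimethylcyclohex-2-en-1-yl]-2,7,11-trimethyltrideca-2,4,6,8,10,12-hexaen-1-ol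
Product: 19 {(2E,4E,6E,8E,10E,12E)-13-[(1R,4R)-4-hydroxy-2,6,6-trimethylcyclohex-2-en-1-yl]-2,7,11-trimethyltrideca-2,4,6,8,10,12-hexaen-1-yl}triphenylphosphonium bromide
Conditions: PPh3·HBr, MeOH/CH2Cl2, 0 °C
Reagents that add atoms: triphenylphosphine hydrobromide, [Br-].[PH+](c1ccccc1)(c1ccccc1)c1ccccc1
Why: The primary polyenylic alcohol ionises very easily to a delocalised cation that PPh3 should trap at the terminal carbon (SN1-type Wittig-salt formation), keeping the all-E chain.

Step 14
Reactants: 20 (4R,6R)-4-hydroxy-2,2,6-trimethylcyclohexan-1-one (actinol)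
Product: 21 (4R,6R)-4-[(tert-butyldimethylsilyl)oxy]-2,2,6-trimethylcyclohexan-1-one
Conditions: tBuMe2SiCl, imidazole, DMF, rt
Reagents that add atoms: tert-butyldimethylsilyl chloride, CC(C)(C)[Si](C)(C)Cl
Why: Standard silylation of the secondary alcohol protects it for the enolate chemistry and leaves both stereocentres unchanged.

Step 15
Reactants: 21 (4R,6R)-4-[(tert-butyldimethylsilyl)oxy]-2,2,6-trimethylcyclohexan-1-one
Product: 22 (4R)-4-[(tert-butyldimethylsilyl)oxy]-2,6,6-trimethylcyclohex-1-en-1-yl trifluoromethanesulfonate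
Conditions: LiN(iPr)2, THF, −78 → 0 °C; PhNTf2, −78 °C → rt; aq. NH4Cl
Reagents that add atoms: N-phenylbis(trifluoromethanesulfonimide), O=S(=O)(N(c1ccccc1)S(=O)(=O)C(F)(F)F)C(F)(F)F
Why: Deprotonation can only occur at the methyl-bearing α-carbon (the other is quaternary), so trapping of the enolate should give a single tetrasubstituted enol triflate, erasing that stereocentre and keeping the silyloxy carbon (carotenoid C3).

Step 16
Reactants: 22 (4R)-4-[(tert-butyldimethylsilyl)oxy]-2,6,6-trimethylcyclohex-1-en-1-yl trifluoromethanesulfonate; 23 allyltributylstannane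
Product: 24 tert-butyldimethyl{[(1R)-3,5,5-trimethyl-4-(prop-2-en-1-yl)cyclohex-3-en-1-yl]oxy}silane
Conditions: Pd(PPh3)4 (5 mol%), LiCl (3 equiv), THF, reflux
Reagents that add atoms: none
Why: Stille coupling of the vinyl triflate with the allylstannane under the LiCl protocol (zerovalent palladium) should give the skipped diene and forms the C6–C7 bond of the β end.

Step 17
Reactants: 24 tert-butyldimethyl{[(1R)-3,5,5-trimethyl-4-(prop-2-en-1-yl)cyclohex-3-en-1-yl]oxy}silane
Product: 25 2-[(4R)-4-[(tert-butyldimethylsilyl)oxy]-2,6,6-trimethylcyclohex-1-en-1-yl]acetaldehyde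
Conditions: OsO4 (2 mol%), NaIO4 (4 equiv), 2,6-lutidine, dioxane/H2O 3:1, rt
Reagents that add atoms: sodium periodate (oxygen donor through OsO4), [Na+].[O-]I(=O)(=O)=O
Why: Lemieux–Johnson cleavage should occur only at the monosubstituted alkene, because the tetrasubstituted ring alkene flanked by the gem-dimethyl group is too hindered for osmylation, giving the β,γ-unsaturated aldehyde under buffered, non-isomerising conditions.

Step 18
Reactants: 25 2-[(4R)-4-[(tert-butyldimethylsilyl)oxy]-2,6,6-trimethylcyclohex-1-en-1-yl]acetaldehyde; 26 vinylmagnesium bromide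
Product: 27 1-[(4R)-4-[(tert-butyldimethylsilyl)oxy]-2,6,6-trimethylcyclohex-1-en-1-yl]but-3-en-2-ol (both C8 epimers)
Conditions: THF, −78 °C; aq. NH4Cl
Reagents that add atoms: none
Why: Grignard 1,2-addition to the aldehyde at low temperature (to limit enolisation) should give the allylic alcohol; the new carbinol centre C8 is uncontrolled and is oxidised in step 19.

Step 19
Reactants: 27 1-[(4R)-4-[(tert-butyldimethylsilyl)oxy]-2,6,6-trimethylcyclohex-1-en-1-yl]but-3-en-2-ol
Product: 28 1-[(4R)-4-[(tert-butyldimethylsilyl)oxy]-2,6,6-trimethylcyclohex-1-en-1-yl]but-3-en-2-one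
Conditions: Dess–Martin periodinane, NaHCO3, CH2Cl2, 0 °C
Reagents that add atoms: none
Why: Dess–Martin oxidation under buffered, non-basic conditions should give the vinyl ketone without shifting the ring double bond; it is used at once.

Step 20
Reactants: 28 1-[(4R)-4-[(tert-butyldimethylsilyl)oxy]-2,6,6-trimethylcyclohex-1-en-1-yl]but-3-en-2-one; 29 2,2-dimethoxyacetaldehyde (60% in water)
Product: 30 4-hydroxy-5,5-dimethoxy-3-methylidene-1-[(4R)-4-[(tert-butyldimethylsilyl)oxy]-2,6,6-trimethylcyclohex-1-en-1-yl]pentan-2-one (both C10 epimers)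
Conditions: DABCO (30 mol%), 1,4-dioxane/H2O 1:1, rt
Reagents that add atoms: none
Why: Morita–Baylis–Hillman reaction: DABCO adds to the vinyl ketone and the ammonium enolate should add to the activated α-oxygenated aldehyde, forming the C9–C10 bond and leaving C19 as the exocyclic methylene; the C10 carbinol centre is uncontrolled and erased in step 21.

Step 21
Reactants: 30 4-hydroxy-5,5-dimethoxy-3-methylidene-1-[(4R)-4-[(tert-butyldimethylsilyl)oxy]-2,6,6-trimethylcyclohex-1-en-1-yl]pentan-2-one; 31 (2E)-dodec-2-enoic acid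
Product: 33 (2E)-4,4-dimethoxy-2-{2-[(4R)-4-[(tert-butyldimethylsilyl)oxy]-2,6,6-trimethylcyclohex-1-en-1-yl]acetyl}but-2-en-1-yl (2E)-dodec-2-enoate, via secondary allylic ester 32 (not isolated)
Conditions: N,N′-dicyclohexylcarbodiimide, 4-(dimethylamino)pyridine (10 mol%), CH2Cl2, 0 °C → rt; then DABCO (20 mol%), THF, 50 °C
Reagents that add atoms: none
Why: Steglich esterification of the secondary allylic alcohol followed by the amine-catalysed 1,3-acyloxy shift of Morita–Baylis–Hillman esters (SN2′ attack of DABCO at the methylene, return of the carboxylate at the primary carbon) should give the thermodynamically favoured trisubstituted E alkene with C11 trans to the C8 carbonyl, installing the C19 ester and the C9=C10 geometry in one operation.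

Step 22
Reactants: 33 (2E)-4,4-dimethoxy-2-{2-[(4R)-4-[(tert-butyldimethylsilyl)oxy]-2,6,6-trimethylcyclohex-1-en-1-yl]acetyl}but-2-en-1-yl (2E)-dodec-2-enoate
Product: 34 (2E)-2-{2-[(4R)-4-hydroxy-2,6,6-trimethylcyclohex-1-en-1-yl]acetyl}-4-oxobut-2-en-1-yl (2E)-dodec-2-enoate
Conditions: HCl (1 M aq.), THF, 0 °C → rt
Reagents that add atoms: water, O
Why: Dilute aqueous acid should hydrolyse the dimethyl acetal to the aldehyde and cleave the secondary silyl ether, while the allylic ester, which sits on an electron-poor alkene and cannot ionise, and the E ene-dione survive.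

Step 23
Reactants: 19 {(2E,4E,6E,8E,10E,12E)-13-[(1R,4R)-4-hydroxy-2,6,6-trimethylcyclohex-2-en-1-yl]-2,7,11-trimethyltrideca-2,4,6,8,10,12-hexaen-1-yl}triphenylphosphonium bromide; 34 (2E)-2-{2-[(4R)-4-hydroxy-2,6,6-trimethylcyclohex-1-en-1-yl]acetyl}-4-oxobut-2-en-1-yl (2E)-dodec-2-enoate
Product: 36 (3R,3′R,6′R)-3,3′-dihydroxy-8-oxo-7,8-dihydro-β,ε-caroten-19-yl (2E)-dodec-2-enoate (all-E; the target), via 11Z isomer 35 (not isolated)
Conditions: 1,2-epoxybutane (excess), CH2Cl2, 45 °C (sealed); then I2 (1 mol%), CH2Cl2, daylight, rt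
Reagents that add atoms: none
Why: Wittig olefination under neutral conditions (the epoxide scavenges HBr and releases the ylide gradually) should condense chemoselectively at the aldehyde of 34, leaving ketone, ester and free hydroxyls untouched, and iodine-catalysed equilibration converts the 11Z isomer 35 into the all-E target without affecting any stereocentre.

## Compound list

1 | methyl 2,2-dimethylpent-4-enoate | C=CCC(C)(C)C(=O)OC | starting material
2 | lithium (trimethylsilyl)acetylide | [Li]C#C[Si](C)(C)C | starting material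
3 | 3-(2-methylpent-4-en-2-yl)-1,5-bis(trimethylsilyl)penta-1,4-diyn-3-ol | C=CCC(C)(C)C(O)(C#C[Si](C)(C)C)C#C[Si](C)(C)C | intermediate
4 | [3-(2-methylpent-4-en-2-yl)penta-1,4-diyne-1,5-diyl]bis(trimethylsilane) | C=CCC(C)(C)C(C#C[Si](C)(C)C)C#C[Si](C)(C)C | intermediate
5 | 4,4-dimethyl-7-(trimethylsilyl)-5-[(trimethylsilyl)ethynyl]hept-6-yn-2-one | CC(=O)CC(C)(C)C(C#C[Si](C)(C)C)C#C[Si](C)(C)C | intermediate
6 | 5-ethynyl-4,4-dimethylhept-6-yn-2-one | CC(=O)CC(C)(C)C(C#C)C#C | intermediate
7 | tert-butyl[(5-ethynyl-4,4-dimethylhept-1-en-6-yn-2-yl)oxy]dimethylsilane | C=C(O[Si](C)(C)C(C)(C)C)CC(C)(C)C(C#C)C#C | intermediate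
8 | (4R)-4-ethynyl-5,5-dimethyl-3-methylidenecyclohexan-1-one | C#C[C@H]1C(=C)CC(=O)CC1(C)C | intermediate
9 | (4S)-4-ethynyl-3,5,5-trimethylcyclohex-2-en-1-one | C#C[C@H]1C(C)=CC(=O)CC1(C)C | intermediate
10 | (1R,4S)-4-ethynyl-3,5,5-trimethylcyclohex-2-en-1-ol | C#C[C@H]1C(C)=C[C@H](O)CC1(C)C | intermediate
11 | but-3-en-2-one (methyl vinyl ketone) | CC(=O)C=C | starting material
12 | (1R,4R)-4-(3-hydroxy-3-methylpent-4-en-1-yn-1-yl)-3,5,5-trimethylcyclohex-2-en-1-ol (C9′ epimers) | C=CC(C)(O)C#C[C@H]1C(C)=C[C@H](O)CC1(C)C | intermediate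
13 | (1R,4R)-4-[(1E)-3-hydroxy-3-methylpenta-1,4-dien-1-yl]-3,5,5-trimethylcyclohex-2-en-1-ol (C9′ epimers) | C=CC(C)(O)/C=C/[C@H]1C(C)=C[C@H](O)CC1(C)C | intermediate
14 | {(2E,4E)-5-[(1R,4R)-4-hydroxy-2,6,6-trimethylcyclohex-2-en-1-yl]-3-methylpenta-2,4-dien-1-yl}triphenylphosphonium bromide | [Br-].C(/C=C(C)/C=C/[C@H]1C(C)=C[C@H](O)CC1(C)C)[P+](c1ccccc1)(c1ccccc1)c1ccccc1 | intermediate
15 | (2E,4E,6E)-2,7-dimethylocta-2,4,6-trienedial | O=C/C(C)=C/C=C/C=C(C)/C=O | starting material
16 | (2E,4E,6E,8Z,10E,12E)-13-[(1R,4R)-4-hydroxy-2,6,6-trimethylcyclohex-2-en-1-yl]-2,7,11-trimethyltrideca-2,4,6,8,10,12-hexaenal | O=C/C(C)=C/C=C/C=C(C)/C=C\C=C(C)\C=C\[C@H]1C(C)=C[C@H](O)CC1(C)C | intermediate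
17 | (2E,4E,6E,8E,10E,12E)-13-[(1R,4R)-4-hydroxy-2,6,6-trimethylcyclohex-2-en-1-yl]-2,7,11-trimethyltrideca-2,4,6,8,10,12-hexaenal | O=C/C(C)=C/C=C/C=C(C)/C=C/C=C(C)/C=C/[C@H]1C(C)=C[C@H](O)CC1(C)C | intermediate
18 | (2E,4E,6E,8E,10E,12E)-13-[(1R,4R)-4-hydroxy-2,6,6-trimethylcyclohex-2-en-1-yl]-2,7,11-trimethyltrideca-2,4,6,8,10,12-hexaen-1-ol | OC/C(C)=C/C=C/C=C(C)/C=C/C=C(C)/C=C/[C@H]1C(C)=C[C@H](O)CC1(C)C | intermediate
19 | {(2E,4E,6E,8E,10E,12E)-13-[(1R,4R)-4-hydroxy-2,6,6-trimethylcyclohex-2-en-1-yl]-2,7,11-trimethyltrideca-2,4,6,8,10,12-hexaen-1-yl}triphenylphosphonium bromide | [Br-].C(/C(C)=C/C=C/C=C(C)/C=C/C=C(C)/C=C/[C@H]1C(C)=C[C@H](O)CC1(C)C)[P+](c1ccccc1)(c1ccccc1)c1ccccc1 | intermediate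
20 | (4R,6R)-4-hydroxy-2,2,6-trimethylcyclohexan-1-one (actinol) | O=C1[C@H](C)C[C@@H](O)CC1(C)C | starting material
21 | (4R,6R)-4-[(tert-butyldimethylsilyl)oxy]-2,2,6-trimethylcyclohexan-1-one | O=C1[C@H](C)C[C@@H](O[Si](C)(C)C(C)(C)C)CC1(C)C | intermediate
22 | (4R)-4-[(tert-butyldimethylsilyl)oxy]-2,6,6-trimethylcyclohex-1-en-1-yl trifluoromethanesulfonate | O=S(=O)(OC1=C(C)C[C@@H](O[Si](C)(C)C(C)(C)C)CC1(C)C)C(F)(F)F | intermediate
23 | allyltributylstannane | C=CC[Sn](CCCC)(CCCC)CCCC | starting material
24 | tert-butyldimethyl{[(1R)-3,5,5-trimethyl-4-(prop-2-en-1-yl)cyclohex-3-en-1-yl]oxy}silane | C=CCC1=C(C)C[C@@H](O[Si](C)(C)C(C)(C)C)CC1(C)C | intermediate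
25 | 2-[(4R)-4-[(tert-butyldimethylsilyl)oxy]-2,6,6-trimethylcyclohex-1-en-1-yl]acetaldehyde | O=CCC1=C(C)C[C@@H](O[Si](C)(C)C(C)(C)C)CC1(C)C | intermediate
26 | vinylmagnesium bromide | C=C[Mg]Br | starting material
27 | 1-[(4R)-4-[(tert-butyldimethylsilyl)oxy]-2,6,6-trimethylcyclohex-1-en-1-yl]but-3-en-2-ol (C8 epimers) | C=CC(O)CC1=C(C)C[C@@H](O[Si](C)(C)C(C)(C)C)CC1(C)C | intermediate
28 | 1-[(4R)-4-[(tert-butyldimethylsilyl)oxy]-2,6,6-trimethylcyclohex-1-en-1-yl]but-3-en-2-one | C=CC(=O)CC1=C(C)C[C@@H](O[Si](C)(C)C(C)(C)C)CC1(C)C | intermediate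
29 | 2,2-dimethoxyacetaldehyde | COC(OC)C=O | starting material
30 | 4-hydroxy-5,5-dimethoxy-3-methylidene-1-[(4R)-4-[(tert-butyldimethylsilyl)oxy]-2,6,6-trimethylcyclohex-1-en-1-yl]pentan-2-one (C10 epimers) | COC(OC)C(O)C(=C)C(=O)CC1=C(C)C[C@@H](O[Si](C)(C)C(C)(C)C)CC1(C)C | intermediate
31 | (2E)-dodec-2-enoic acid | CCCCCCCCC/C=C/C(=O)O | starting material
32 | 1,1-dimethoxy-3-methylidene-4-oxo-5-[(4R)-4-[(tert-butyldimethylsilyl)oxy]-2,6,6-trimethylcyclohex-1-en-1-yl]pentan-2-yl (2E)-dodec-2-enoate | CCCCCCCCC/C=C/C(=O)OC(C(OC)OC)C(=C)C(=O)CC1=C(C)C[C@@H](O[Si](C)(C)C(C)(C)C)CC1(C)C | intermediate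
33 | (2E)-4,4-dimethoxy-2-{2-[(4R)-4-[(tert-butyldimethylsilyl)oxy]-2,6,6-trimethylcyclohex-1-en-1-yl]acetyl}but-2-en-1-yl (2E)-dodec-2-enoate | CCCCCCCCC/C=C/C(=O)OC\C(=C/C(OC)OC)C(=O)CC1=C(C)C[C@@H](O[Si](C)(C)C(C)(C)C)CC1(C)C | intermediate
34 | (2E)-2-{2-[(4R)-4-hydroxy-2,6,6-trimethylcyclohex-1-en-1-yl]acetyl}-4-oxobut-2-en-1-yl (2E)-dodec-2-enoate | CCCCCCCCC/C=C/C(=O)OC\C(=C/C=O)C(=O)CC1=C(C)C[C@@H](O)CC1(C)C | intermediate
35 | (11Z)-isomer of the target | CCCCCCCCC/C=C/C(=O)OC\C(=C/C=C\C(C)=C\C=C\C=C(C)\C=C\C=C(C)\C=C\[C@H]1C(C)=C[C@H](O)CC1(C)C)C(=O)CC1=C(C)C[C@@H](O)CC1(C)C | intermediate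
36 | (3R,3′R,6′R)-3,3′-dihydroxy-8-oxo-7,8-dihydro-β,ε-caroten-19-yl (2E)-dodec-2-enoate (all-E) | CCCCCCCCC/C=C/C(=O)OC\C(=C/C=C/C(C)=C/C=C/C=C(C)/C=C/C=C(C)/C=C/[C@H]1C(C)=C[C@H](O)CC1(C)C)C(=O)CC1=C(C)C[C@@H](O)CC1(C)C | target

## Step count and risks

Total step count: 23. Longest linear sequence: 14 steps (steps 1–13, then step 23).

Steps most likely to fail:

1. Step 6 (Proposed new method). What may go wrong: the chiral gold catalyst may discriminate poorly between the two enantiotopic alkynes, or the configuration at C6′ may erode during the double-bond shift. Fallback (known chemistry, resolution instead of desymmetrisation): it sets out from 7. The ring is closed without induction by the established gold-catalysed silyl enol ether–alkyne carbocyclisation (Ph3PAuCl/AgBF4, CH2Cl2/MeOH, rt), which gives racemic 4-ethynyl-5,5-dimethyl-3-methylidenecyclohexan-1-one F1 and, after DABCO, racemic 4-ethynyl-3,5,5-trimethylcyclohex-2-en-1-one F2. The reduction of step 7 ((S)-oxazaborolidine, catecholborane) then acts as a reagent-controlled divergent reduction of the racemate: the two enantiomers become the diastereomers 10 and (1R,4R)-4-ethynyl-3,5,5-trimethylcyclohex-2-en-1-ol F3, which are separated by chromatography. The route is rejoined at 10, with at most half of the material.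

2. Step 2. What may go wrong: the bis-propargylic cation may take hydride at an alkyne terminus (allene formation) or undergo Meyer–Schuster rearrangement instead of clean propargylic reduction. Fallback (Nicholas chemistry): it sets out from 3. One alkyne is complexed with Co2(CO)8 (CH2Cl2, rt) to give the hexacarbonyldicobalt complex of 3 F4. BF3·OEt2/Et3SiH then effects a Nicholas reduction, in which the cobalt-stabilised cation takes hydride only at the propargylic carbon, to give the hexacarbonyldicobalt complex of 4 F5. Oxidative decomplexation with (NH4)2Ce(NO3)6 in acetone returns to the route at 4.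

3. Step 21. What may go wrong: the 1,3-acyloxy shift may be incomplete or give an E/Z mixture, or the amine may displace the unsaturated acyl group without return. Fallback (bromide instead of acyl migration): it sets out from 30. SN2′ bromination with NBS/Me2S (CH2Cl2, 0 °C), a standard reaction of Morita–Baylis–Hillman alcohols, gives (3Z)-3-(bromomethyl)-5,5-dimethoxy-1-[(4R)-4-[(tert-butyldimethylsilyl)oxy]-2,6,6-trimethylcyclohex-1-en-1-yl]pent-3-en-2-one F6, which has the same double-bond geometry as 33. SN2 displacement of the primary allylic bromide with the caesium salt of 31 (Cs2CO3, DMF, rt) returns to the route at 33.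

## Further compounds

F1 | step 6 | racemic 4-ethynyl-5,5-dimethyl-3-methylidenecyclohexan-1-one | C#CC1C(=C)CC(=O)CC1(C)C
F2 | step 6 | racemic 4-ethynyl-3,5,5-trimethylcyclohex-2-en-1-one | C#CC1C(C)=CC(=O)CC1(C)C
F3 | step 6 | (1R,4R)-4-ethynyl-3,5,5-trimethylcyclohex-2-en-1-ol | C#C[C@@H]1C(C)=C[C@H](O)CC1(C)C
F4 | step 2 | hexacarbonyldicobalt (Co2(CO)6) alkyne complex of 3 | C=CCC(C)(C)C(O)(C#C[Si](C)(C)C)C12C3([Si](C)(C)C)[Co]1(=C=O)(=C=O)(=C=O)[Co]23(=C=O)(=C=O)=C=O
F5 | step 2 | hexacarbonyldicobalt (Co2(CO)6) alkyne complex of 4 | C=CCC(C)(C)C(C#C[Si](C)(C)C)C12C3([Si](C)(C)C)[Co]1(=C=O)(=C=O)(=C=O)[Co]23(=C=O)(=C=O)=C=O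
F6 | step 21 | (3Z)-3-(bromomethyl)-5,5-dimethoxy-1-[(4R)-4-[(tert-butyldimethylsilyl)oxy]-2,6,6-trimethylcyclohex-1-en-1-yl]pent-3-en-2-one | BrC\C(=C/C(OC)OC)C(=O)CC1=C(C)C[C@@H](O[Si](C)(C)C(C)(C)C)CC1(C)C
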